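Slowness opened the meeting: one chemist noted that target forms more slowly late than early in both earlier runs.

| flask | starting material | partner | transfer agent | initiator | remark | time |
|---|---|---|---|---|---|---|
| beta | 0.067 M | 0.25 M | 5 mM | 2.5 mM | run made earlier |  |
| delta | 0.10 M | 0.25 M | 5 mM | 5 mM | run made earlier |  |
| north-east | 0.10 M | 0.250 M | 3.00 mM | 2.5 mM |  | 2.0 min |
| north | 0.10 M | 0.250 M | 2.50 mM | 2.5 mM |  | 2.0 min |
| south-west | 0.10 M | 0.250 M | 8.00 mM | 2.5 mM |  | 2.0 min |
| south-east | 0.10 M | 0.250 M | 1.20 mM | 2.5 mM |  | 2.0 min |
| north-west | 0.10 M | 0.250 M | 5.00 mM | 2.5 mM |  | 2.0 min |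

| run | time / s | target / % | starting material / % |
|---|---|---|---|
| beta | 10.0 | 7.6 | 92.0 |
| beta | 12.0 | 8.1 | 90.2 |
| beta | 20.0 | 12.8 | 84.3 |
| beta | 40.0 | 20.3 | 76.1 |
| delta | 10.0 | 8.9 | 89.7 |
| delta | 12.0 | 11.4 | 86.2 |
| delta | 20.0 | 17.2 | 79.7 |
| delta | 40.0 | 29.2 | 66.8 |

(each reading ± 0.5 percentage points)

- no earlier run changes the charge of transfer agent; that part of a forecast is a guess

1. ranking by amount of target, in percent of the starting material charged, from high to low, at 2.0 min (north-east / north / south-west / south-east / north-west)
2. the amount of target, in percent of the starting material charged of the flask you put first, at 2.0 min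
3. the amount of target, in percent of the starting material charged of the flask you put last, at 2.0 min

She read the fading, pooled over both runs, as 0.0217 s⁻¹, a rough reading given the scatter. So a rate fading at that pace gives by 2.0 min 1.60 times what it gave by 40.0 s.

A colleague then divided target at the last reading by initiator charged, as amounts. Beta gave 5.44 and delta 5.84, although delta held 1.49 times beta's starting material. He therefore dropped starting material from the reckoning and kept the mean, 5.64, as the chain yield, the target made per initiator charged by 40.0 s with agent at 5 mM, a kinetic chain length counted per initiator charged.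

Another member guessed, with no run to support it, that transfer agent ends chains, so that chain yield goes as the inverse of its charge.

The secretary reckoned on this as his own. Initiator is 2.50% of the starting material charged, so he put north-west at 22.5%, north-east at 37.5%, north at 45.0%, south-east at 93.8% and south-west at 14.1%. Going round once more, he added delta's unaccounted 4.00% at its last reading to the south-east answer. That came to 97.8%, under the charge, so the answer stood.

The forecast, on transfer agent guessing “it carries the chain and that its effect saturates”, gave the reverse of the secretary's order: south-west > north-west > north-east > north > south-east, from 46% down to 22%.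

The simulation gives south-east > north > north-east > north-west > south-west, from 96.8% down to 12.0%.

    partner + first chain carrier → target + second chain carrier (k = 7.60 × 10⁵ L mol⁻¹ s⁻¹)
    2 idle radical → ended radicals (k = 1.60 × 10⁹ L mol⁻¹ s⁻¹)
    2 second chain carrier → ended chains (k = 7.00 × 10⁸ L mol⁻¹ s⁻¹)
    transfer agent + first chain carrier → side product + idle radical (kL = 1.80 × 10⁶ L mol⁻¹ s⁻¹)
    starting material + second chain carrier → released group + first chain carrier (k = 8.60 × 10⁵ L mol⁻¹ s⁻¹)
    partner → decomposed reagent (k = 0.0240 s⁻¹)
    2 starting material → homo dimer (k = 0.00570 L mol⁻¹ s⁻¹)
    starting material + initiating radical → capped initiator + first chain carrier (k = 4.00 × 10⁶ L mol⁻¹ s⁻¹)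
    initiator → 2 initiating radical (k = 0.00520 s⁻¹)

The chain yield of 5.64 had given south-east 93.8%, and that flask stands at 96.8%. It had given south-west 14.1%, and that flask stands at 12.0%. The neighbouring flask is south-east with initiator cut to 0.00630 equiv. The same reckoning, chain yield times that initiator share, times the time factor 1.60, times the agent ratio, gives it 23.6%. The neighbour makes 21.1% and keeps 70% of its starting material.

The data come from a simulation on assumed constants, and the scatter is random.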